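**Plan**
1. Numbering: ring A = ten-membered lactone, C1 (ester C=O) to C9 (O–CHMe), C10 = methyl; second chain C1' (γ-lactone C=O), C2', C3' (enol ether carbon) to C9', C10' = methyl; ring B = γ-lactone (O3–C1'–C2'–C4–C3), ring C = tetrahydrofuran, ring D = tetrahydropyran.
2. Cuts, in retro order: the O6'–C3' enol ether of ring C; C2'–C3' (acylation); ring B at O3–C1' and C4–C2' (Meldrum's acid + a ring A enone); ring A at C5–C6 (alkenyl iodide + aldehyde, then oxidation) and at the C1–O ester.
3. Enabling feature: in ring A the C6 ketone sits next to C5H2 and the ring-fusion carbon C4, the saturated form of a 4-en-6-one, and C6(=O)–C5–C4–C2'–C1'(=O) is a 1,5-dicarbonyl span; C5–C6 is therefore the alkenyl–carbonyl bond of an enone and C4–C2' its Michael bond.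
4. Forward: ring D (Achmatowicz) → open-chain ester → ring A by C5–C6 closure → ring B (Michael addition, lactonization) → acylation at C2' → ring C.
5. Stereochemistry: C3 from (S)-α-hydroxy-γ-butyrolactone and C9 from (R)-hex-5-en-2-ol; C5' by Ru-catalysed transfer hydrogenation, relayed to C9' and C6' by substrate control; C4 by attack on the outer face of the ring A E-enone under control of C3; the E enol ether by acid equilibration.
6. The C2' nucleophile is kept untethered: delivery from O3 would add syn to O3 with H3 eclipsing the alkene and should give the trans ring fusion.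

Key step: step 14

Remark: the C6 carbinol epimers of 22 and the C2' epimers of 27 and 30–31 are carried as mixtures, since both carbons become sp2; TBS = tert-butyldimethylsilyl.

Step 1
Reactants: 1 2-acetyl-5-methylfuran; 2 diethyl carbonate
Product: 3 ethyl 3-(5-methylfuran-2-yl)-3-oxopropanoate
Conditions: NaH, THF, 65 °C; then AcOH
Reagents that add atoms: none
Why: Claisen-type C-ethoxycarbonylation of the methyl ketone enolate, pulled forward by deprotonation of the β-keto ester.

Step 2
Reactants: 3 ethyl 3-(5-methylfuran-2-yl)-3-oxopropanoate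
Product: 4 ethyl (3S)-3-hydroxy-3-(5-methylfuran-2-yl)propanoate
Conditions: RuCl[(S,S)-TsDPEN](p-cymene) (1 mol %), HCO2H/Et3N 5:2, 25 °C
Reagents that add atoms: none
Why: Noyori asymmetric transfer hydrogenation of a heteroaryl ketone; the (S,S) catalyst should deliver hydride to the face that gives the S carbinol (C5'), as it does for aryl alkyl ketones.

Step 3
Reactants: 4 ethyl (3S)-3-hydroxy-3-(5-methylfuran-2-yl)propanoate
Product: 5 ethyl 2-[(2S)-6-hydroxy-6-methyl-3-oxo-3,6-dihydro-2H-pyran-2-yl]acetate (anomers)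
Conditions: NBS, NaHCO3, NaOAc, THF/H2O 4:1, 0 °C
Reagents that add atoms: water O
Why: Achmatowicz rearrangement, in which oxidation of the furan to the ene-dione and closure of the carbinol oxygen onto the methyl ketone give the pyranone hemiketal without touching the carbinol centre.

Step 4
Reactants: 5 ethyl 2-[(2S)-6-hydroxy-6-methyl-3-oxo-3,6-dihydro-2H-pyran-2-yl]acetate
Product: 6 ethyl 2-[(2S,6R)-6-methyl-3-oxo-3,6-dihydro-2H-pyran-2-yl]acetate
Conditions: Et3SiH, CF3CO2H, CH2Cl2, −40 to 0 °C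
Reagents that add atoms: none
Why: Kishi reductive deoxygenation, in which the acid ionises the hemiketal to the oxocarbenium ion and the silane adds axially, which should set the 2,6-cis relation (C9' R) from the C5' centre.

Step 5
Reactants: 6 ethyl 2-[(2S,6R)-6-methyl-3-oxo-3,6-dihydro-2H-pyran-2-yl]acetate
Product: 7 ethyl 2-[(2S,6R)-6-methyl-3-oxooxan-2-yl]acetate
Conditions: H2 (1 atm), Pd/C, EtOAc, 25 °C
Reagents that add atoms: none
Why: Heterogeneous hydrogenation of the enone C=C, which makes no stereocentre and leaves the thermodynamically preferred 2,6-cis ketone.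

Step 6
Reactants: 7 ethyl 2-[(2S,6R)-6-methyl-3-oxooxan-2-yl]acetate
Product: 9 (3aS,5R,7aS)-5-methylhexahydro-2H-furo[3,2-b]pyran-2-one, via hydroxy ester 8 (not isolated)
Conditions: LiBH(s-Bu)3, THF, −78 °C; AcOH; then PPTS, PhMe, 60 °C
Reagents that add atoms: none
Why: The bulky borohydride attacks the pyranone from the equatorial direction to give the axial alcohol cis to the C5' side chain (C6' S, substrate control), which lactonizes to the cis-fused bicycle.

Step 7
Reactants: 9 (3aS,5R,7aS)-5-methylhexahydro-2H-furo[3,2-b]pyran-2-one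
Product: 12 2-[(2S,3S,6R)-3-(tert-butyldimethylsilyloxy)-6-methyloxan-2-yl]acetic acid, via lithium hydroxy carboxylate 10 (not isolated), via bis-silyl compound 11 (not isolated)
Conditions: LiOH, THF/H2O, 25 °C; evaporate; TBSCl, imidazole, DMF, 40 °C; then AcOH/THF/H2O, 25 °C
Reagents that add atoms: lithium hydroxide [Li+].[OH-]; tert-butyldimethylsilyl chloride CC(C)(C)[Si](C)(C)Cl
Why: Saponification opens the lactone, silylation caps both oxygens and the labile silyl ester is hydrolysed selectively, the standard way to an O-silylated γ-hydroxy acid that cannot relactonize.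

Step 8
Reactants: 13 (S)-3-hydroxydihydrofuran-2(3H)-one
Product: 14 (S)-3-(tert-butyldimethylsilyloxy)dihydrofuran-2(3H)-one
Conditions: TBSCl, imidazole, DMF, 25 °C
Reagents that add atoms: tert-butyldimethylsilyl chloride CC(C)(C)[Si](C)(C)Cl
Why: Routine silylation of the secondary alcohol; the bought C3 centre is not involved.

Step 9
Reactants: 14 (S)-3-(tert-butyldimethylsilyloxy)dihydrofuran-2(3H)-one
Product: 15 (3S)-3-(tert-butyldimethylsilyloxy)tetrahydrofuran-2-ol (anomers)
Conditions: i-Bu2AlH, CH2Cl2, −78 °C; aq. potassium sodium tartrate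
Reagents that add atoms: none
Why: Partial reduction of the lactone to the lactol, whose tetrahedral aluminate is stable at low temperature.

Step 10
Reactants: 15 (3S)-3-(tert-butyldimethylsilyloxy)tetrahydrofuran-2-ol; 16 iodoform
Product: 17 (3S,4E)-3-(tert-butyldimethylsilyloxy)-5-iodopent-4-en-1-ol
Conditions: CrCl2, THF/dioxane, 0 to 25 °C
Reagents that add atoms: none
Why: Takai olefination of the open hydroxy aldehyde form of the lactol by the geminal dichromium species from iodoform, which should give the E iodoalkene without epimerising the α-silyloxy centre under these non-basic conditions.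

Step 11
Reactants: 17 (3S,4E)-3-(tert-butyldimethylsilyloxy)-5-iodopent-4-en-1-ol
Product: 18 (3S,4E)-3-(tert-butyldimethylsilyloxy)-5-iodopent-4-enoic acid
Conditions: TEMPO (cat.), PhI(OAc)2, MeCN/H2O, 25 °C
Reagents that add atoms: water O
Why: Oxoammonium oxidation of the primary alcohol through the aldehyde hydrate to the acid under mildly acidic conditions that leave the alkenyl iodide and silyl ether alone.

Step 12
Reactants: 18 (3S,4E)-3-(tert-butyldimethylsilyloxy)-5-iodopent-4-enoic acid; 19 (R)-hex-5-en-2-ol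
Product: 20 (2R)-hex-5-en-2-yl (3S,4E)-3-(tert-butyldimethylsilyloxy)-5-iodopent-4-enoate
Conditions: DCC, DMAP (cat.), CH2Cl2, 0 to 25 °C
Reagents that add atoms: none
Why: Steglich esterification at the acid carbonyl, which keeps the C9 carbinol configuration (O-acylation) and joins the two bought stereocentres.

Step 13
Reactants: 20 (2R)-hex-5-en-2-yl (3S,4E)-3-(tert-butyldimethylsilyloxy)-5-iodopent-4-enoate
Product: 21 (2R)-5-oxopentan-2-yl (3S,4E)-3-(tert-butyldimethylsilyloxy)-5-iodopent-4-enoate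
Conditions: OsO4 (cat.), NaIO4, 2,6-lutidine, dioxane/H2O, 25 °C
Reagents that add atoms: osmium tetroxide O=[Os](=O)(=O)=O; sodium periodate [Na+].[O-]I(=O)(=O)=O
Why: Lemieux–Johnson cleavage of the electron-richer terminal alkene, which should outpace attack on the electron-poor, hindered iodoalkene.

Step 14
Reactants: 21 (2R)-5-oxopentan-2-yl (3S,4E)-3-(tert-butyldimethylsilyloxy)-5-iodopent-4-enoate
Product: 22 (4S,5E,10R)-4-(tert-butyldimethylsilyloxy)-7-hydroxy-10-methyl-3,4,7,8,9,10-hexahydro-2H-oxecin-2-one (7-epimers)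
Conditions: CrCl2 (excess), NiCl2 (1 mol %), degassed DMF, 25 °C, 2 mM, syringe-pump addition
Reagents that add atoms: none
Why: NiCl2 is reduced by CrCl2 to zerovalent nickel, which inserts into the C5–I bond; transmetalation gives an E-alkenyl species of trivalent chromium that adds to the C6 aldehyde (Nozaki–Hiyama–Kishi reaction), so the C5–C6 bond closes ring A. The closest known reaction type is the Cr/Ni-mediated ring closure of ω-iodoalkenyl aldehydes to ten-membered lactones that carry an allylic silyl ether. Ring A closes in a 10-exo-trig mode onto the aldehyde carbonyl and no other ring forms. The new carbinol centre at C6 is not controlled and need not be, because step 15 makes it the ketone; C3 and C9 are untouched and the E geometry of the alkenyl metal is retained. The step needs chemoselectivity for the aldehyde over the two esters, which alkenyl chromium reagents provide, and ring closure over oligomerization, which high dilution with slow addition should secure.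

Step 15
Reactants: 22 (4S,5E,10R)-4-(tert-butyldimethylsilyloxy)-7-hydroxy-10-methyl-3,4,7,8,9,10-hexahydro-2H-oxecin-2-one
Product: 23 (4S,5E,10R)-4-(tert-butyldimethylsilyloxy)-10-methyl-3,4,9,10-tetrahydro-2H-oxecine-2,7(8H)-dione
Conditions: Dess–Martin periodinane, CH2Cl2, 0 to 25 °C
Reagents that add atoms: none
Why: Dess–Martin oxidation converts both allylic alcohol epimers into one E-enone, the Michael acceptor for C4.

Step 16
Reactants: 23 (4S,5E,10R)-4-(tert-butyldimethylsilyloxy)-10-methyl-3,4,9,10-tetrahydro-2H-oxecine-2,7(8H)-dione; 24 Meldrum's acid (2,2-dimethyl-1,3-dioxane-4,6-dione)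
Product: 25 5-[(4S,5S,10R)-4-(tert-butyldimethylsilyloxy)-10-methyl-2,7-dioxooxecan-5-yl]-2,2-dimethyl-1,3-dioxane-4,6-dione
Conditions: Et3N (0.2 equiv), MeCN, 25 °C
Reagents that add atoms: none
Why: Michael addition of the soft Meldrum's acid anion to the strained E-enone; the ring chain at C2 shields one face of C4=C5 and the bulky C3 silyl ether should lie in the enone plane, so attack should come from the outer face next to H3 and set C4 (S), the cis fusion.

Step 17
Reactants: 25 5-[(4S,5S,10R)-4-(tert-butyldimethylsilyloxy)-10-methyl-2,7-dioxooxecan-5-yl]-2,2-dimethyl-1,3-dioxane-4,6-dione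
Product: 27 ring A/B lactone acid (γ-lactone cis-fused at C3/C4; CO2H on C2'), via hydroxy Meldrum adduct 26 (not isolated)
Conditions: HF·pyridine, pyridine, THF, 0 to 25 °C; then PhMe, 80 °C
Reagents that add atoms: none
Why: Fluoride frees the C3 hydroxyl, which opens the Meldrum's acid ring intramolecularly (5-exo-trig acyl substitution, loss of acetone) and closes ring B on the face fixed in step 16.

Step 18
Reactants: 27 ring A/B lactone acid; 12 2-[(2S,3S,6R)-3-(tert-butyldimethylsilyloxy)-6-methyloxan-2-yl]acetic acid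
Product: 30 ring A/B β-keto lactone carrying the ring D acyl group on C2', via acyl imidazolide 28 (not isolated), via acylated malonic acid 29 (not isolated)
Conditions: 12, CDI, THF, 25 °C; then 27, MgCl2, Et3N, MeCN, 0 to 25 °C; aq. citric acid
Reagents that add atoms: none
Why: Masamune-type decarboxylative Claisen condensation, in which the magnesium enolate of the malonic half-ester (the lactone acid) is C-acylated by the acyl imidazolide and the acyl malonic acid loses CO2 on acidification, leaving the C6 ketone unenolised.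

Step 19
Reactants: 30 ring A/B β-keto lactone carrying the ring D acyl group on C2'
Product: 32 cordycicadin C, via hydroxy ketone 31 (not isolated)
Conditions: aq. HF, MeCN, 0 to 25 °C; then PPTS, PhH, 50 °C, 4 Å sieves
Reagents that add atoms: none
Why: Acid removes the last silyl ether, the C6' hydroxyl adds to the C3' ketone (5-exo-trig hemiketal) and loss of water gives the enol ether conjugated to the lactone, with acid equilibration expected to favour the E isomer (ring oxygen anti to the lactone carbonyl).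

**Compound list**
1 | 2-acetyl-5-methylfuran | CC(=O)c1ccc(C)o1 | starting material
2 | diethyl carbonate | CCOC(=O)OCC | starting material
3 | ethyl 3-(5-methylfuran-2-yl)-3-oxopropanoate | CCOC(=O)CC(=O)c1ccc(C)o1 | intermediate
4 | ethyl (3S)-3-hydroxy-3-(5-methylfuran-2-yl)propanoate | CCOC(=O)C[C@H](O)c1ccc(C)o1 | intermediate
5 | ethyl 2-[(2S)-6-hydroxy-6-methyl-3-oxo-3,6-dihydro-2H-pyran-2-yl]acetate (anomers) | CCOC(=O)C[C@@H]1OC(C)(O)C=CC1=O | intermediate
6 | ethyl 2-[(2S,6R)-6-methyl-3-oxo-3,6-dihydro-2H-pyran-2-yl]acetate | CCOC(=O)C[C@@H]1O[C@H](C)C=CC1=O | intermediate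
7 | ethyl 2-[(2S,6R)-6-methyl-3-oxooxan-2-yl]acetate | CCOC(=O)C[C@@H]1O[C@H](C)CCC1=O | intermediate
8 | ethyl 2-[(2S,3S,6R)-3-hydroxy-6-methyloxan-2-yl]acetate (hydroxy ester) | CCOC(=O)C[C@@H]1O[C@H](C)CC[C@@H]1O | intermediate
9 | (3aS,5R,7aS)-5-methylhexahydro-2H-furo[3,2-b]pyran-2-one | O=C1C[C@@H]2O[C@H](C)CC[C@@H]2O1 | intermediate
10 | lithium 2-[(2S,3S,6R)-3-hydroxy-6-methyloxan-2-yl]acetate (lithium hydroxy carboxylate) | [Li+].[O-]C(=O)C[C@@H]1O[C@H](C)CC[C@@H]1O | intermediate
11 | tert-butyldimethylsilyl 2-[(2S,3S,6R)-3-(tert-butyldimethylsilyloxy)-6-methyloxan-2-yl]acetate (bis-silyl compound) | CC(C)(C)[Si](C)(C)OC(=O)C[C@@H]1O[C@H](C)CC[C@@H]1O[Si](C)(C)C(C)(C)C | intermediate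
12 | 2-[(2S,3S,6R)-3-(tert-butyldimethylsilyloxy)-6-methyloxan-2-yl]acetic acid | OC(=O)C[C@@H]1O[C@H](C)CC[C@@H]1O[Si](C)(C)C(C)(C)C | intermediate
13 | (S)-3-hydroxydihydrofuran-2(3H)-one ((S)-α-hydroxy-γ-butyrolactone) | O[C@H]1CCOC1=O | starting material
14 | (S)-3-(tert-butyldimethylsilyloxy)dihydrofuran-2(3H)-one | CC(C)(C)[Si](C)(C)O[C@H]1CCOC1=O | intermediate
15 | (3S)-3-(tert-butyldimethylsilyloxy)tetrahydrofuran-2-ol (anomers) | CC(C)(C)[Si](C)(C)O[C@H]1CCOC1O | intermediate
16 | iodoform | IC(I)I | starting material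
17 | (3S,4E)-3-(tert-butyldimethylsilyloxy)-5-iodopent-4-en-1-ol | OCC[C@H](O[Si](C)(C)C(C)(C)C)/C=C/I | intermediate
18 | (3S,4E)-3-(tert-butyldimethylsilyloxy)-5-iodopent-4-enoic acid | OC(=O)C[C@H](O[Si](C)(C)C(C)(C)C)/C=C/I | intermediate
19 | (R)-hex-5-en-2-ol | C[C@@H](O)CCC=C | starting material
20 | (2R)-hex-5-en-2-yl (3S,4E)-3-(tert-butyldimethylsilyloxy)-5-iodopent-4-enoate | C=CCC[C@@H](C)OC(=O)C[C@H](O[Si](C)(C)C(C)(C)C)/C=C/I | intermediate
21 | (2R)-5-oxopentan-2-yl (3S,4E)-3-(tert-butyldimethylsilyloxy)-5-iodopent-4-enoate | O=CCC[C@@H](C)OC(=O)C[C@H](O[Si](C)(C)C(C)(C)C)/C=C/I | intermediate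
22 | (4S,5E,10R)-4-(tert-butyldimethylsilyloxy)-7-hydroxy-10-methyl-3,4,7,8,9,10-hexahydro-2H-oxecin-2-one (7-epimers) | C[C@@H]1CCC(O)/C=C/[C@@H](O[Si](C)(C)C(C)(C)C)CC(=O)O1 | intermediate
23 | (4S,5E,10R)-4-(tert-butyldimethylsilyloxy)-10-methyl-3,4,9,10-tetrahydro-2H-oxecine-2,7(8H)-dione | C[C@@H]1CCC(=O)/C=C/[C@@H](O[Si](C)(C)C(C)(C)C)CC(=O)O1 | intermediate
24 | Meldrum's acid (2,2-dimethyl-1,3-dioxane-4,6-dione) | CC1(C)OC(=O)CC(=O)O1 | starting material
25 | 5-[(4S,5S,10R)-4-(tert-butyldimethylsilyloxy)-10-methyl-2,7-dioxooxecan-5-yl]-2,2-dimethyl-1,3-dioxane-4,6-dione | C[C@@H]1CCC(=O)C[C@@H](C2C(=O)OC(C)(C)OC2=O)[C@@H](O[Si](C)(C)C(C)(C)C)CC(=O)O1 | intermediate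
26 | 5-[(4S,5S,10R)-4-hydroxy-10-methyl-2,7-dioxooxecan-5-yl]-2,2-dimethyl-1,3-dioxane-4,6-dione (hydroxy Meldrum adduct) | C[C@@H]1CCC(=O)C[C@@H](C2C(=O)OC(C)(C)OC2=O)[C@@H](O)CC(=O)O1 | intermediate
27 | ring A/B lactone acid: ring A keto lactone (C3 S, C4 S, C9 R) with the γ-lactone O3–C1'(=O)–C2'H(CO2H)–C4 cis-fused at C3/C4 (C2' epimers) | C[C@@H]1CCC(=O)C[C@H]2C(C(=O)O)C(=O)O[C@H]2CC(=O)O1 | intermediate
28 | 1-{2-[(2S,3S,6R)-3-(tert-butyldimethylsilyloxy)-6-methyloxan-2-yl]acetyl}imidazole (acyl imidazolide) | O=C(C[C@@H]1O[C@H](C)CC[C@@H]1O[Si](C)(C)C(C)(C)C)n1ccnc1 | intermediate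
29 | acylated malonic acid: 27 with C2' also carrying the acyl group C3'(=O)–C4'H2–[(2S,3S,6R)-3-(TBS-oxy)-6-methyloxan-2-yl] | C[C@@H]1CCC(=O)C[C@H]2C(C(=O)O)(C(=O)C[C@@H]3O[C@H](C)CC[C@@H]3O[Si](C)(C)C(C)(C)C)C(=O)O[C@H]2CC(=O)O1 | intermediate
30 | ring A/B β-keto lactone: 29 after loss of CO2, C2'H between the lactone C=O and the C3' ketone (C2' epimers) | C[C@@H]1CCC(=O)C[C@H]2C(C(=O)C[C@@H]3O[C@H](C)CC[C@@H]3O[Si](C)(C)C(C)(C)C)C(=O)O[C@H]2CC(=O)O1 | intermediate
31 | hydroxy ketone: 30 with the C6' silyl ether cleaved to OH | C[C@@H]1CCC(=O)C[C@H]2C(C(=O)C[C@@H]3O[C@H](C)CC[C@@H]3O)C(=O)O[C@H]2CC(=O)O1 | intermediate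
32 | cordycicadin C (C3 S, C4 S, C9 R, C5' S, C6' S, C9' R, C2'=C3' E) | C[C@@H]1CCC(=O)C[C@H]2/C(=C3/C[C@@H]4O[C@H](C)CC[C@@H]4O3)C(=O)O[C@H]2CC(=O)O1 | target

**Count:** 19 steps in total; the longest linear sequence is 12 steps (13 → 32, steps 8 to 19); the ring D branch (steps 1 to 7) joins at step 18.

**Steps most likely to fail**

Step 14. Intermolecular addition may outrun ring closure, and the alkenyl chromium species may be protonated before it reaches the aldehyde, because a ten-membered ring holding an E-alkene has to form. The fallback sets out from aldehyde 21 and comes back at enone 23. It moves the same C5–C6 bond formation to the acid chloride level under palladium catalysis. Oxidation with NaClO2, NaH2PO4 and 2-methyl-2-butene would give (4R)-4-{[(3S,4E)-3-(tert-butyldimethylsilyloxy)-5-iodopent-4-enoyl]oxy}pentanoic acid F1. Iodine–tin exchange with (Bu3Sn)2 and PdCl2(PPh3)2 would give (4R)-4-{[(3S,4E)-3-(tert-butyldimethylsilyloxy)-5-(tributylstannyl)pent-4-enoyl]oxy}pentanoic acid F2. 1-Chloro-N,N,2-trimethylpropenylamine would then give the corresponding acid chloride F3. This would be cyclised by intramolecular Stille acylation with Pd2(dba)3 and tri(2-furyl)phosphine in toluene at high dilution, which gives 23 without the oxidation step.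

Step 16. The nucleophile may add to the wrong face (syn to the C3 silyl ether), or the addition to the hindered β-carbon may be unfavourable and revert. The fallback sets out from enone 23 and comes back at acid 27. It replaces substrate control by catalyst control. Dibenzyl malonate would be added under iminium catalysis by a 9-amino-9-deoxy-epi-cinchona primary amine salt (the pseudo-enantiomer matched to the C4 S face) to give dibenzyl 2-[(4S,5S,10R)-4-(tert-butyldimethylsilyloxy)-10-methyl-2,7-dioxooxecan-5-yl]malonate F4. HF·pyridine would give dibenzyl 2-[(4S,5S,10R)-4-hydroxy-10-methyl-2,7-dioxooxecan-5-yl]malonate F5. PPTS in toluene at 80 °C would close ring B to the benzyl ester of lactone acid 27 F6. Hydrogenolysis (H2, Pd/C) would then return 27.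

Step 18. Acid 27 may lose CO2 before it is C-acylated, or the hindered magnesium enolate may be O-acylated or not react. The fallback sets out from acid 12 (through imidazolide 28) and enone 23 and comes back at target 32. It makes the C2'–C3' bond before the Michael addition. Imidazolide 28 and the lithium enolate of methyl acetate (LiN(SiMe3)2, THF, −78 °C) would give methyl 4-[(2S,3S,6R)-3-(tert-butyldimethylsilyloxy)-6-methyloxan-2-yl]-3-oxobutanoate F7. Its Michael addition to 23 (catalytic Cs2CO3, MeCN) would give the adduct methyl 2-[(4S,5S,10R)-4-(tert-butyldimethylsilyloxy)-10-methyl-2,7-dioxooxecan-5-yl]-4-[(2S,3S,6R)-3-(tert-butyldimethylsilyloxy)-6-methyloxan-2-yl]-3-oxobutanoate F8. HF·pyridine would give the corresponding dihydroxy keto ester F9. PPTS in toluene at 80 °C should then close ring B (loss of methanol) and ring C (loss of water) to 32. The risk carried by this fallback is closure of O3 onto the C3' ketone instead of the ester.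

Further compounds
F1 | step 14 | (4R)-4-{[(3S,4E)-3-(tert-butyldimethylsilyloxy)-5-iodopent-4-enoyl]oxy}pentanoic acid | OC(=O)CC[C@@H](C)OC(=O)C[C@H](O[Si](C)(C)C(C)(C)C)/C=C/I
F2 | step 14 | (4R)-4-{[(3S,4E)-3-(tert-butyldimethylsilyloxy)-5-(tributylstannyl)pent-4-enoyl]oxy}pentanoic acid | OC(=O)CC[C@@H](C)OC(=O)C[C@H](O[Si](C)(C)C(C)(C)C)/C=C/[Sn](CCCC)(CCCC)CCCC
F3 | step 14 | (4R)-4-{[(3S,4E)-3-(tert-butyldimethylsilyloxy)-5-(tributylstannyl)pent-4-enoyl]oxy}pentanoyl chloride | ClC(=O)CC[C@@H](C)OC(=O)C[C@H](O[Si](C)(C)C(C)(C)C)/C=C/[Sn](CCCC)(CCCC)CCCC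
F4 | step 16 | dibenzyl 2-[(4S,5S,10R)-4-(tert-butyldimethylsilyloxy)-10-methyl-2,7-dioxooxecan-5-yl]malonate | C[C@@H]1CCC(=O)C[C@@H](C(C(=O)OCc2ccccc2)C(=O)OCc2ccccc2)[C@@H](O[Si](C)(C)C(C)(C)C)CC(=O)O1
F5 | step 16 | dibenzyl 2-[(4S,5S,10R)-4-hydroxy-10-methyl-2,7-dioxooxecan-5-yl]malonate | C[C@@H]1CCC(=O)C[C@@H](C(C(=O)OCc2ccccc2)C(=O)OCc2ccccc2)[C@@H](O)CC(=O)O1
F6 | step 16 | benzyl ester of ring A/B lactone acid 27 | C[C@@H]1CCC(=O)C[C@H]2C(C(=O)OCc3ccccc3)C(=O)O[C@H]2CC(=O)O1
F7 | step 18 | methyl 4-[(2S,3S,6R)-3-(tert-butyldimethylsilyloxy)-6-methyloxan-2-yl]-3-oxobutanoate | COC(=O)CC(=O)C[C@@H]1O[C@H](C)CC[C@@H]1O[Si](C)(C)C(C)(C)C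
F8 | step 18 | methyl 2-[(4S,5S,10R)-4-(tert-butyldimethylsilyloxy)-10-methyl-2,7-dioxooxecan-5-yl]-4-[(2S,3S,6R)-3-(tert-butyldimethylsilyloxy)-6-methyloxan-2-yl]-3-oxobutanoate | C[C@@H]1CCC(=O)C[C@@H](C(C(=O)OC)C(=O)C[C@@H]2O[C@H](C)CC[C@@H]2O[Si](C)(C)C(C)(C)C)[C@@H](O[Si](C)(C)C(C)(C)C)CC(=O)O1
F9 | step 18 | methyl 2-[(4S,5S,10R)-4-hydroxy-10-methyl-2,7-dioxooxecan-5-yl]-4-[(2S,3S,6R)-3-hydroxy-6-methyloxan-2-yl]-3-oxobutanoate | C[C@@H]1CCC(=O)C[C@@H](C(C(=O)OC)C(=O)C[C@@H]2O[C@H](C)CC[C@@H]2O)[C@@H](O)CC(=O)O1
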